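## The problem

Compound 21 is a 1,4-benzoquinone in which all six ring carbons are substituted. With the ring numbered C1(=O), C2(OH), C3(CH3), C4(=O), C5(OH), C6(chain), no ring C–H is left for late functionalisation, so the complete pattern has to come out of the ring-forming event. The methyl group at C3 and the (E)-nonadec-14-enyl chain at C6 must end up para, and because the two carbon substituents differ, C-alkylation of a preformed symmetric dihydroxyquinone could not tell the two positions apart. There is no stereocentre, and the only stereochemical element is the E double bond between C14' and C15' of the chain, thirteen methylenes from the ring, so nothing in the molecule can direct its geometry. It has to be made by an intrinsically trans-selective reaction and then kept away from hydrogenation, halogens, peracids and strong acid. The 2,5-dihydroxyquinone is a doubly vinylogous acid, a metal chelator and a redox-active electrophile, and is best carried as a dialkyl ether and released last. The enabling feature is the run C4–C5–C6–C1, three oxygenated carbons and one alkylated carbon in a row, which is the pattern of a squarate-derived 3-alkoxy-2-alkylcyclobutenone with a carbinol carbon, while C2–C3 is a 2-alkoxypropenyl unit (enol ether carbon C2, methyl-bearing carbon C3).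

## Retrosynthesis

**21 to 20.** The two O–H bonds of 21 are traced back to O–alkyl bonds, so 21 comes from the dialkoxyquinone 20 by hydrolysis of its two vinylogous ester groups. The ethers keep every intermediate neutral and non-chelating. Methyl and ethyl ethers come directly from the ring-forming chemistry and leave by addition–elimination with hydroxide, whereas benzyl or allyl ethers would need hydrogenolysis or metal catalysis that endangers the alkene. The forward step only has to displace two alkoxides from quinone carbons.

**20 to 19.** Quinone 20 is the oxidation product of hydroquinone 19, and no skeletal bond is cut. Hydroquinone 19 is the natural product of the ring-forming step. The forward step asks only that 19 be oxidised deliberately before air does it unselectively.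

**19 to 16 (key disconnection).** The ring of 19 is opened at C1–C2 and contracted by rejoining C1 to C4. This leads back through cyclohexadienone 18 and dienylketene 17 to cyclobutenone 16. Cuts that build the benzene ring from three components or from open-chain carbonyl compounds leave oxygens to be added afterwards. This cut forms one skeletal bond in an intramolecular pericyclic cascade and delivers all four ring oxygens at the final oxidation level. The price is a strained, acid-sensitive precursor. Precursor 16 is simpler because its substituents can be installed one at a time by carbonyl additions to a four-membered ring. The forward reaction must open the ring with the hydroxyl turning outward and close the ketene onto the enol ether carbon.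

**16 to 11 and 15.** The bond between the carbinol carbon and the propenyl carbon (ring bond C4–C3 of 21) is cut. This gives cyclobutenedione 11 and the lithiated enol ether 15, which comes from bromide 14. The reverse order of introduction would interchange the chain and an oxygen substituent on the final ring. The chosen order uses the fact that the carbonyl of 11 next to the methoxy-bearing carbon is the ketone-like one. The forward step must deliver 15 to that carbonyl only, and 15 must live long enough, which is why lithium cis to ethoxy is specified.

**14 to 12.** Bromide 14 is traced to ethyl prop-1-enyl ether 12. In the forward sense bromine addition gives dibromide 13 and dehydrobromination gives 14. This one-flask preparation from a bulk chemical is preferred to hydrometallation of an alkoxyalkyne, which would put the metal trans to oxygen. The forward reaction must lose the α-bromine together with the C2 proton and favour bromine cis to ethoxy.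

**11 to 8 and 9.** The ring–chain bond (C6–C1' of 21) is cut to give dimethyl squarate 8 and Grignard reagent 9 from bromide 7. The adduct 10 is converted to 11 in the same flask. Squarate 8 supplies four contiguous ring carbons with three of the target's oxygens in place. It also lets an unstabilised primary alkyl group be attached by plain carbonyl addition, more directly than a cross-coupling to a halogenated quinone. The forward step must stop at mono-addition.

**7 to 1 and 3.** Bromide 7 is cut between C13' and C14' of the chain. The path runs through alkenol 6 and alkynol 5 to 13-bromotridecan-1-ol 2 and 1-hexyne 3 (as acetylide 4), and 2 comes from diol 1. An alkyne precursor is preferred to a Wittig, Julia or cross-metathesis union because dissolving-metal reduction gives the E alkene without any directing group. The sp–sp3 alkylation joins two commercial fragments of thirteen and six carbons. The forward sequence asks for monobromination of a symmetric diol, alkylation beside a free hydroxyl, and an Appel reaction.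

## Roads not taken

Alternative 1: Dötz benzannulation.
- Cut: C4–C5, C6–C1 and C1–C2. The ring is assembled from the alkenyl carbene complex (CO)5Cr=C(OMe)C(CH3)=CH2 A2, which supplies C2, C3 and C4, from the terminal alkyne (E)-henicos-16-en-1-yne A3, which supplies C5 and C6, and from one carbonyl ligand of A2, which becomes C1.
- Forward key step: A2, A3 and the carbonyl ligand combine to 4-methoxy-5-methyl-2-[(E)-nonadec-14-enyl]phenol A1.
- Merits: it is convergent, and a terminal alkyne reliably places its substituent next to the new phenol carbon, which fixes chain and methyl para. The isolated alkene should be tolerated, and A3 is one acetylide alkylation away from 7.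
- Weak points: A1 carries oxygen only at C1 and C4, while C2 and C5 are C–H. Oxidation would give 2-methyl-5-[(E)-nonadec-14-enyl]cyclohexa-2,5-diene-1,4-dione A4, and two oxygens would then have to be added to the electrophilic quinone A4. That means amine addition, oxidation and hydrolysis, or double epoxidation and rearrangement, in the presence of the chain alkene. The carbene complex A2 is consumed in stoichiometric amount.
- Comparison: as a ring construction this road is at least as dependable as the squarate expansion, and it avoids the fragile lithiated enol ether 15. Against that, the chosen plan's ring-forming step gives all four oxygens at the right oxidation level, so only an oxidation and a hydrolysis follow.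

Alternative 2: alkynone–malonate Michael–Claisen annulation.
- Cut: C6–C1 and C3–C2.
- Forward key step: the anion of dimethyl malonate A7 adds to the chain-bearing alkyne carbon of (E)-tetracos-19-en-4-yn-3-one A6. The ethyl ketone enolate then acylates one ester group and closes the ring to methyl 2,4-dihydroxy-3-methyl-6-[(E)-nonadec-14-enyl]benzoate A5.
- Merits: A7 is a bulk chemical, no cryogenic organometallic is needed in the ring formation, and the para relation is fixed by the structure of A6.
- Weak points: A5 has only the C2 and C4 oxygens. The ester carbon at C1 has to be excised and replaced by oxygen (reduction to the aldehyde and Dakin oxidation, or decarboxylation and oxidation), and C5–H has to be oxidised. That is four or five redox steps on an electron-rich arene. The Michael adduct must also reach the alkene geometry that allows the Claisen closure.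
- Comparison: the ring-forming step is operationally simpler and cheaper than the squarate sequence. The chosen plan offsets this with oxidation-level economy, needing two steps after the ring is made and not about five.

Alternative 3: [5+1] triketone aldol aromatisation.
- Cut: C1–C6 and C5–C6. The diketone 1,5-dimethoxy-3-methylpentane-2,4-dione A9 supplies C1–C5 with the methyl group and all four oxygens. The ester carbon of methyl (E)-icos-15-enoate A10 becomes C6.
- Forward key step: the dianion of A9 is acylated at one terminus by A10, and the other terminus then adds to the new ketone. Dehydration and enolisation give 4,6-dimethoxy-2-methyl-5-[(E)-nonadec-14-enyl]benzene-1,3-diol A8.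
- Merits: A8 already has the complete oxygen pattern. Oxidative demethylation would give 2-hydroxy-5-methoxy-3-methyl-6-[(E)-nonadec-14-enyl]cyclohexa-2,5-diene-1,4-dione A11, and A11 is one hydrolysis from 21. The chain comes from the fatty ester A10 with no organometallic attachment.
- Weak points: A9 is not an article of commerce and needs a crossed Claisen condensation with a regiochemical problem of its own. The dianion must form at a methoxymethyl terminus. After acylation the triketone is fully enolised, so the second bond must form at a deactivated carbonyl. Ring closure through an enol oxygen to a six-membered oxygen heterocycle competes. The acidic product consumes a second equivalent of dianion.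
- Comparison: in oxidation-state economy this road equals the chosen plan, and in step count it could beat it. The chosen plan's advantage is that every bond is made by a reaction with close precedent on its substrate class. Its regiochemistry is fixed by connectivity and not by a contest between enolisation sites.

Key step: step 8

## Route

Assumption: 21 is drawn as one of two degenerate tautomers of the 2,5-dihydroxy-1,4-benzoquinone, so which ring carbons are called carbonyls is a convention and both drawings are the same compound.

Step 1
Reactants: 1 tridecane-1,13-diol
Product: 2 13-bromotridecan-1-ol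
Conditions: 48% aq. HBr (1.2 equiv), toluene, reflux
Reagents that add atoms: hydrogen bromide, Br
Why: Substitution of one protonated hydroxyl by bromide (SN2); in the two-phase aqueous HBr/toluene system the bromo alcohol passes into toluene, where it reacts much more slowly than the diol, which is the established basis of selective monobromination of α,ω-diols.

Step 2
Reactants: 2 13-bromotridecan-1-ol; 3 1-hexyne
Product: 5 nonadec-14-yn-1-ol, via hex-1-ynyllithium 4 (not isolated)
Conditions: 3 (2.5 equiv), n-BuLi (2.4 equiv), THF, −78 → 0 °C; then 2, DMPU, 0 °C → rt; H2O
Reagents that add atoms: none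
Why: SN2 alkylation of a lithium acetylide by a primary bromide, accelerated by the dipolar cosolvent; one equivalent of 4 serves as base for the hydroxyl, and the lithium alkoxide so formed is a far weaker nucleophile than the acetylide, so C-alkylation should prevail over ether formation.

Step 3
Reactants: 5 nonadec-14-yn-1-ol
Product: 6 (E)-nonadec-14-en-1-ol
Conditions: Na, NH3(l)/THF, −33 °C; then solid NH4Cl
Reagents that add atoms: none
Why: Dissolving-metal reduction of an isolated internal alkyne; the vinyl radical anion and vinyl anion adopt the trans geometry before protonation by ammonia, which sets the E alkene, and the sodium alkoxide of the remote alcohol is a spectator while an isolated alkene is not reduced further.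

Step 4
Reactants: 6 (E)-nonadec-14-en-1-ol
Product: 7 (E)-19-bromononadec-5-ene [(E)-nonadec-14-enyl bromide]
Conditions: CBr4, PPh3, CH2Cl2, 0 °C
Reagents that add atoms: carbon tetrabromide, BrC(Br)(Br)Br
Why: Appel reaction; the alkoxyphosphonium ion is displaced by bromide in an SN2 step under neutral conditions that leave the E alkene untouched.

Step 5
Reactants: 7 (E)-19-bromononadec-5-ene; 8 dimethyl squarate (3,4-dimethoxycyclobut-3-ene-1,2-dione)
Product: 11 3-methoxy-4-[(E)-nonadec-14-enyl]cyclobut-3-ene-1,2-dione, via Grignard reagent 9 (not isolated), via magnesium alkoxide adduct 10 (not isolated)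
Conditions: Mg, THF, rt → 40 °C; then 8, THF, −78 °C; then (CF3CO)2O, −78 → 0 °C; H2O
Reagents that add atoms: water, O
Why: Grignard formation from the primary bromide and 1,2-addition to one of the two equivalent carbonyls of 8 at low temperature, where alkoxide 10 resists a second addition; trifluoroacetylation of the tertiary alkoxide, ionisation to the methoxy-stabilised cyclobutenyl cation and hydrolysis with loss of methanol give the 3-alkyl-4-methoxycyclobutenedione, the standard squarate-to-cyclobutenedione sequence.

Step 6
Reactants: 12 ethyl prop-1-enyl ether (commercial cis/trans mixture)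
Product: 14 (Z)-2-bromo-1-ethoxyprop-1-ene, via dibromo ether 13 (not isolated)
Conditions: Br2, pentane, −78 °C; then PhNEt2, 90 °C; fractional distillation
Reagents that add atoms: bromine, BrBr
Why: Electrophilic addition of bromine to the enol ether, then amine-promoted loss of HBr from the α-bromo ether through its oxocarbenium ion (C1–Br ionises, C2–H is lost), the established bromination–dehydrobromination route from vinyl ethers to β-bromovinyl ethers; both diastereomers of 13 converge on the same cation, and by analogy with the parent vinyl ether the isomer with bromine cis to ethoxy should predominate and be purified by distillation.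

Step 7
Reactants: 14 (Z)-2-bromo-1-ethoxyprop-1-ene; 11 3-methoxy-4-[(E)-nonadec-14-enyl]cyclobut-3-ene-1,2-dione
Product: 16 4-[(Z)-1-ethoxyprop-1-en-2-yl]-4-hydroxy-3-methoxy-2-[(E)-nonadec-14-enyl]cyclobut-2-en-1-one (racemic), via lithiated enol ether 15 (not isolated)
Conditions: 14, t-BuLi (2.0 equiv), THF, −78 °C; then 11, THF, −78 °C; cold H2O, Et2O
Reagents that add atoms: none
Why: Bromine–lithium exchange with retention gives the vinyllithium with lithium cis to ethoxy, the geometry in which β-elimination of LiOEt is slow at −78 °C; it adds 1,2 to the carbonyl of 11 beside the methoxy-bearing carbon because the other carbonyl is a deactivated vinylogous ester, which fixes the later para relation of chain and methyl. The carbinol carbon is the only stereocentre, is formed racemic and is erased in step 8; the cold non-acidic quench protects the β-ethoxyallylic alcohol.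

Step 8
Reactants: 16 4-[(Z)-1-ethoxyprop-1-en-2-yl]-4-hydroxy-3-methoxy-2-[(E)-nonadec-14-enyl]cyclobut-2-en-1-one
Product: 19 2-ethoxy-5-methoxy-3-methyl-6-[(E)-nonadec-14-enyl]benzene-1,4-diol, via dienylketene 17 (not isolated), via cyclohexadienone 18 (not isolated)
Conditions: degassed toluene, 110 °C, Ar, base-washed glassware
Reagents that add atoms: none
Why: Thermal conrotatory 4π-electrocyclic opening of the cyclobutenone breaks the C1–C4 bond of 16 and gives dienylketene 17; as in all such openings of 4-hydroxy- and 4-alkoxycyclobutenones the donor hydroxyl rotates outward, which turns the ethoxypropenyl group inward, toward the ketene carbon. Ketene 17 then closes the six-membered carbocycle by a thermal disrotatory 6π-electrocyclisation that joins the ketene carbon (ring C1 of 21) to the ethoxy-bearing alkene carbon (C2), and the resulting cyclohexa-2,4-dienone 18 enolises irreversibly to the aromatic hydroquinone 19. The closest known reaction type is the thermal ring expansion of squarate-derived 4-alkenyl- and 4-aryl-4-hydroxycyclobutenones to hydroquinones (Moore rearrangement). No stereocentre is created, since the carbinol centre of 16 and the sp3 carbon of 18 both become aromatic carbons. The selectivity needed is periselectivity, closure of the ketene onto the alkene and not capture by the hydroxyl or by a second molecule; it is secured by the outward rotation of the hydroxyl and by the intramolecular six-centre closure, while regiochemistry needs no control because all six ring atoms and their substituents are already connected in 16. The ethoxy group sits on the inside of the closing terminus, but the sp-hybridised ketene carbon is sterically undemanding, so closure should remain fast. At 110 °C under argon the isolated E alkene and both enol ether groups are thermally inert, and exclusion of oxygen and acid keeps 19 and the β-ethoxyallylic alcohol of 16 intact until the rearrangement is complete.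

Step 9
Reactants: 19 2-ethoxy-5-methoxy-3-methyl-6-[(E)-nonadec-14-enyl]benzene-1,4-diol
Product: 20 2-ethoxy-5-methoxy-3-methyl-6-[(E)-nonadec-14-enyl]cyclohexa-2,5-diene-1,4-dione
Conditions: Ag2O, Et2O, rt
Reagents that add atoms: none
Why: Two-electron oxidation of an electron-rich hydroquinone to the para-quinone by Ag2O, the usual finish of squarate ring expansions; neither the isolated alkene nor the vinylogous esters are affected.

Step 10
Reactants: 20 2-ethoxy-5-methoxy-3-methyl-6-[(E)-nonadec-14-enyl]cyclohexa-2,5-diene-1,4-dione
Product: 21 2,5-dihydroxy-3-methyl-6-[(E)-nonadec-14-enyl]cyclohexa-2,5-diene-1,4-dione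
Conditions: 2 M aq. NaOH, MeOH/THF, rt → 50 °C; then 2 M HCl to pH 1
Reagents that add atoms: sodium hydroxide, [Na+].[OH-]
Why: Hydroxide adds to the alkoxy-bearing quinone carbons (vinylogous ester carbons) and expels methoxide and ethoxide by addition–elimination; the resulting dianion of the dihydroxyquinone is resonance-stabilised and resists further attack, and acidification releases 21 with the E alkene inert throughout.

## Compound list

1 | tridecane-1,13-diol | OCCCCCCCCCCCCCO | starting material
2 | 13-bromotridecan-1-ol | OCCCCCCCCCCCCCBr | intermediate
3 | 1-hexyne | CCCCC#C | starting material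
4 | hex-1-ynyllithium (not isolated) | CCCCC#C[Li] | intermediate
5 | nonadec-14-yn-1-ol | CCCCC#CCCCCCCCCCCCCCO | intermediate
6 | (E)-nonadec-14-en-1-ol | CCCC/C=C/CCCCCCCCCCCCCO | intermediate
7 | (E)-19-bromononadec-5-ene | CCCC/C=C/CCCCCCCCCCCCCBr | intermediate
8 | dimethyl squarate (3,4-dimethoxycyclobut-3-ene-1,2-dione) | COC1=C(OC)C(=O)C1=O | starting material
9 | (E)-nonadec-14-enylmagnesium bromide (not isolated) | CCCC/C=C/CCCCCCCCCCCCC[Mg]Br | intermediate
10 | bromomagnesium 2,3-dimethoxy-1-[(E)-nonadec-14-enyl]-4-oxocyclobut-2-en-1-olate (racemic, not isolated) | CCCC/C=C/CCCCCCCCCCCCCC1(O[Mg]Br)C(OC)=C(OC)C1=O | intermediate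
11 | 3-methoxy-4-[(E)-nonadec-14-enyl]cyclobut-3-ene-1,2-dione | CCCC/C=C/CCCCCCCCCCCCCC1=C(OC)C(=O)C1=O | intermediate
12 | ethyl prop-1-enyl ether (cis/trans mixture) | CC=COCC | starting material
13 | 1,2-dibromo-1-ethoxypropane (diastereomer mixture, not isolated) | CC(Br)C(Br)OCC | intermediate
14 | (Z)-2-bromo-1-ethoxyprop-1-ene (bromine cis to ethoxy) | C/C(Br)=C/OCC | intermediate
15 | (1-ethoxyprop-1-en-2-yl)lithium, lithium cis to ethoxy (geometry of 14 retained, E by the sequence rule; not isolated) | C/C([Li])=C/OCC | intermediate
16 | 4-[(Z)-1-ethoxyprop-1-en-2-yl]-4-hydroxy-3-methoxy-2-[(E)-nonadec-14-enyl]cyclobut-2-en-1-one (racemic) | CCCC/C=C/CCCCCCCCCCCCCC1=C(OC)C(O)(/C(C)=C\OCC)C1=O | intermediate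
17 | (3Z,5Z)-6-ethoxy-4-hydroxy-3-methoxy-5-methyl-2-[(E)-nonadec-14-enyl]hexa-1,3,5-trien-1-one (dienylketene, not isolated) | CCCC/C=C/CCCCCCCCCCCCCC(=C=O)/C(OC)=C(O)\C(C)=C/OCC | intermediate
18 | 6-ethoxy-4-hydroxy-3-methoxy-5-methyl-2-[(E)-nonadec-14-enyl]cyclohexa-2,4-dien-1-one (racemic, not isolated) | CCCC/C=C/CCCCCCCCCCCCCC1=C(OC)C(O)=C(C)C(OCC)C1=O | intermediate
19 | 2-ethoxy-5-methoxy-3-methyl-6-[(E)-nonadec-14-enyl]benzene-1,4-diol | CCCC/C=C/CCCCCCCCCCCCCc1c(OC)c(O)c(C)c(OCC)c1O | intermediate
20 | 2-ethoxy-5-methoxy-3-methyl-6-[(E)-nonadec-14-enyl]cyclohexa-2,5-diene-1,4-dione | CCCC/C=C/CCCCCCCCCCCCCC1=C(OC)C(=O)C(C)=C(OCC)C1=O | intermediate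
21 | 2,5-dihydroxy-3-methyl-6-[(E)-nonadec-14-enyl]cyclohexa-2,5-diene-1,4-dione | CCCC/C=C/CCCCCCCCCCCCCC1=C(O)C(=O)C(C)=C(O)C1=O | target

## Step count and risk

Total steps: 10. Longest linear sequence: 9 steps (steps 1–5 and 7–10, from 1). Step 6 is a one-step branch.

**Step 8 (key step).** The most likely failure is ionisation of the tertiary β-ethoxyallylic hydroxyl of 16 on warm glass or with trace acid. Allylic transposition onto the enol ether and loss of ethanol would then compete with the electrocyclic opening. A second concern is that the inward ethoxy group slows the 6π closure enough for the ketene to be captured intermolecularly by a hydroxyl.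
Fallback: setting out from 11 and 15, the lithium alkoxide formed in step 7 would be trapped in the flask with Me3SiCl before work-up. This gives 4-[(Z)-1-ethoxyprop-1-en-2-yl]-3-methoxy-2-[(E)-nonadec-14-enyl]-4-(trimethylsilyloxy)cyclobut-2-en-1-one F1. It has no free hydroxyl to ionise or to trap a ketene. Heating in toluene should take it through the same opening and closure to 2-ethoxy-5-methoxy-3-methyl-6-[(E)-nonadec-14-enyl]-4-(trimethylsilyloxy)phenol F2. Oxidation with (NH4)2Ce(NO3)6 in aqueous MeCN at 0 °C removes the silyl group and returns to the route at 20.

**Step 6.** The dehydrobromination may favour the isomer with bromine trans to ethoxy, or give a mixture that distillation does not resolve. The lithium reagent from that isomer would collapse by β-elimination to propyne and LiOEt in step 7. The same fallback covers decomposition of 15 itself.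
Fallback: setting out from 11, commercial isopropenylmagnesium bromide in THF at −78 °C would give 4-hydroxy-3-methoxy-2-[(E)-nonadec-14-enyl]-4-(prop-1-en-2-yl)cyclobut-2-en-1-one F3. Thermolysis in toluene should give 3-methoxy-5-methyl-2-[(E)-nonadec-14-enyl]benzene-1,4-diol F4, and Ag2O then gives 3-methoxy-5-methyl-2-[(E)-nonadec-14-enyl]cyclohexa-2,5-diene-1,4-dione F5. Nucleophilic epoxidation with H2O2 and Na2CO3 should take place at the methyl-bearing quinone double bond, the one not deactivated by methoxy, and give 3-methoxy-1-methyl-4-[(E)-nonadec-14-enyl]-7-oxabicyclo[4.1.0]hept-3-ene-2,5-dione F6. Aqueous NaOH should open the epoxide by enolisation at the ring C–H and β-elimination of the epoxide oxygen, and cleave the remaining vinylogous methyl ester in the same operation. Acidification returns to the route at 21.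

**Step 5.** Wurtz coupling during Grignard formation, or sluggish and then double addition to the sparingly soluble squarate at −78 °C, would erode the supply of 11.
Fallback: setting out from 7, NaI in acetone would give (E)-19-iodononadec-5-ene F7. Iodine–lithium exchange with t-BuLi (2 equiv) in Et2O/pentane at −78 °C gives (E)-nonadec-14-enyllithium F8. The alkene is too remote for cyclisation. Addition to 8 gives lithium 2,3-dimethoxy-1-[(E)-nonadec-14-enyl]-4-oxocyclobut-2-en-1-olate F9, and (CF3CO)2O followed by water returns to the route at 11.

**Step 2.** With the hydroxyl unprotected, O-alkylation of the lithium alkoxide by a second molecule of bromide, or E2 elimination, could consume 2 before the acetylide does.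
Fallback: setting out from 2, dihydropyran with pyridinium p-toluenesulfonate would give 2-(13-bromotridecoxy)oxane F10. Alkylation with 4 in THF/DMPU gives 2-(nonadec-14-ynoxy)oxane F11, and p-TsOH in MeOH returns to the route at 5.

## Further compounds

F1 | step 8 | 4-[(Z)-1-ethoxyprop-1-en-2-yl]-3-methoxy-2-[(E)-nonadec-14-enyl]-4-(trimethylsilyloxy)cyclobut-2-en-1-one (racemic) | CCCC/C=C/CCCCCCCCCCCCCC1=C(OC)C(O[Si](C)(C)C)(/C(C)=C\OCC)C1=O
F2 | step 8 | 2-ethoxy-5-methoxy-3-methyl-6-[(E)-nonadec-14-enyl]-4-(trimethylsilyloxy)phenol | CCCC/C=C/CCCCCCCCCCCCCc1c(OC)c(O[Si](C)(C)C)c(C)c(OCC)c1O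
F3 | step 6 | 4-hydroxy-3-methoxy-2-[(E)-nonadec-14-enyl]-4-(prop-1-en-2-yl)cyclobut-2-en-1-one (racemic) | CCCC/C=C/CCCCCCCCCCCCCC1=C(OC)C(O)(C(C)=C)C1=O
F4 | step 6 | 3-methoxy-5-methyl-2-[(E)-nonadec-14-enyl]benzene-1,4-diol | CCCC/C=C/CCCCCCCCCCCCCc1c(OC)c(O)c(C)cc1O
F5 | step 6 | 3-methoxy-5-methyl-2-[(E)-nonadec-14-enyl]cyclohexa-2,5-diene-1,4-dione | CCCC/C=C/CCCCCCCCCCCCCC1=C(OC)C(=O)C(C)=CC1=O
F6 | step 6 | 3-methoxy-1-methyl-4-[(E)-nonadec-14-enyl]-7-oxabicyclo[4.1.0]hept-3-ene-2,5-dione (racemic) | CCCC/C=C/CCCCCCCCCCCCCC1=C(OC)C(=O)C2(C)OC2C1=O
F7 | step 5 | (E)-19-iodononadec-5-ene | CCCC/C=C/CCCCCCCCCCCCCI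
F8 | step 5 | (E)-nonadec-14-enyllithium | CCCC/C=C/CCCCCCCCCCCCC[Li]
F9 | step 5 | lithium 2,3-dimethoxy-1-[(E)-nonadec-14-enyl]-4-oxocyclobut-2-en-1-olate (racemic) | CCCC/C=C/CCCCCCCCCCCCCC1(O[Li])C(OC)=C(OC)C1=O
F10 | step 2 | 2-(13-bromotridecoxy)oxane | BrCCCCCCCCCCCCCOC1CCCCO1
F11 | step 2 | 2-(nonadec-14-ynoxy)oxane | CCCCC#CCCCCCCCCCCCCCOC1CCCCO1
A1 | alternative 1 | 4-methoxy-5-methyl-2-[(E)-nonadec-14-enyl]phenol | CCCC/C=C/CCCCCCCCCCCCCc1cc(OC)c(C)cc1O
A2 | alternative 1 | pentacarbonyl[methoxy(prop-1-en-2-yl)methylidene]chromium | COC(C(C)=C)=[Cr](=C=O)(=C=O)(=C=O)(=C=O)=C=O
A3 | alternative 1 | (E)-henicos-16-en-1-yne | CCCC/C=C/CCCCCCCCCCCCCC#C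
A4 | alternative 1 | 2-methyl-5-[(E)-nonadec-14-enyl]cyclohexa-2,5-diene-1,4-dione | CCCC/C=C/CCCCCCCCCCCCCC1=CC(=O)C(C)=CC1=O
A5 | alternative 2 | methyl 2,4-dihydroxy-3-methyl-6-[(E)-nonadec-14-enyl]benzoate | CCCC/C=C/CCCCCCCCCCCCCc1cc(O)c(C)c(O)c1C(=O)OC
A6 | alternative 2 | (E)-tetracos-19-en-4-yn-3-one | CCCC/C=C/CCCCCCCCCCCCCC#CC(=O)CC
A7 | alternative 2 | dimethyl malonate | COC(=O)CC(=O)OC
A8 | alternative 3 | 4,6-dimethoxy-2-methyl-5-[(E)-nonadec-14-enyl]benzene-1,3-diol | CCCC/C=C/CCCCCCCCCCCCCc1c(OC)c(O)c(C)c(O)c1OC
A9 | alternative 3 | 1,5-dimethoxy-3-methylpentane-2,4-dione | COCC(=O)C(C)C(=O)COC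
A10 | alternative 3 | methyl (E)-icos-15-enoate | CCCC/C=C/CCCCCCCCCCCCCC(=O)OC
A11 | alternative 3 | 2-hydroxy-5-methoxy-3-methyl-6-[(E)-nonadec-14-enyl]cyclohexa-2,5-diene-1,4-dione | CCCC/C=C/CCCCCCCCCCCCCC1=C(OC)C(=O)C(C)=C(O)C1=O
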